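**Strategy.** Ring atoms of the cyclohexenone are called C1 (C=O), C2 (propanoate), C3 (trimethylcyclohexyl), C4, C5 and C6 (CH2O). The enone C1(=O)–C2=C3 with its saturated C4–C5 link is the electrocyclisation product of a 3-oxy-hexatriene C5=C6–C1(O)=C2–C3=C4. The route therefore rests on a [3+3] annulation: an allylsilane that already holds C2–C3–C4, the quaternary carbon and the α-methyl ester centre is acylated at C2 by a three-carbon acid chloride (C1–C2), and the derived silyloxytriene closes C4–C5 in the same flask. The ring emerges as its C1=C6 silyl enol ether, the substrate for a catalytic asymmetric hydroxymethylation at C6.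

Key step: step 8

Assumption: the ligand enantiomer named in step 1 is that expected to give the (S)-quaternary carbon; if a first run shows the opposite sense, the mirror-image ligand is used with nothing else changed, and any minor enantiomer from step 1 becomes a diastereomer at 11 and is removed there. In step 9, the ligand enantiomer that furnishes the (S)-CH2OH carbon, as shown by a first run, is the one used.

Positions C1–C6 in the Why lines are the ring positions defined in the strategy paragraph.

**Step 1**
Reactants: 1 3-methylcyclohex-2-en-1-one; 2 phenylboronic acid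
Product: 3 (3S)-3-methyl-3-phenylcyclohexan-1-one
Conditions: Pd(OCOCF3)2 (5 mol%), (R)-4-tert-butyl-2-(pyridin-2-yl)-4,5-dihydrooxazole (6 mol%), NH4PF6 (30 mol%), H2O (5 equiv), ClCH2CH2Cl, 40 °C
Reagents that add atoms: none
Why: Palladium-catalysed asymmetric conjugate addition of an arylboronic acid to a β-substituted cyclic enone, in which the chiral pyridine-oxazoline ligand selects the enone face during carbopalladation and so sets the quaternary carbon, the (R)-ligand being expected to give the (S)-ketone.

**Step 2**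
Reactants: 3 (3S)-3-methyl-3-phenylcyclohexan-1-one
Product: 4 [(1S)-1,3,3-trimethylcyclohexyl]benzene
Conditions: Me2Zn, TiCl4 (gives Me2TiCl2, 2.2 equiv), CH2Cl2, −30 °C → rt
Reagents that add atoms: dimethyltitanium dichloride, C[Ti](C)(Cl)Cl (made in the flask from dimethylzinc, C[Zn]C, and TiCl4)
Why: Geminal dimethylation of a ketone by Me2TiCl2 (methyl addition, ionisation of the titanium alkoxide to a tertiary cation, second methyl transfer), which cannot touch the quaternary stereocentre because it carries no leaving group.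

**Step 3**
Reactants: 4 [(1S)-1,3,3-trimethylcyclohexyl]benzene
Product: 5 (1S)-1,3,3-trimethylcyclohexane-1-carboxylic acid
Conditions: RuCl3·xH2O (5 mol%), NaIO4 (15 equiv), CCl4/MeCN/H2O, rt
Reagents that add atoms: sodium periodate, [Na+].[O-]I(=O)(=O)=O; water, O
Why: RuO4-mediated oxidative degradation of a phenyl ring to a carboxylic acid, which should be clean here because the saturated ring has no tertiary C–H and the quaternary centre is inert.

**Step 4**
Reactants: 6 methyl (2S)-3-bromo-2-methylpropanoate; 7 benzyl alcohol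
Product: 8 benzyl (2S)-3-bromo-2-methylpropanoate
Conditions: 7 (3 equiv), Ti(OiPr)4 (10 mol%), PhMe, 90 °C, MeOH distilled off
Reagents that add atoms: none
Why: Titanate-catalysed transesterification under neutral conditions exchanges methyl for benzyl, so that the acid can be released at the end by hydrogenolysis, without base that could epimerise the α-centre or eliminate HBr.

**Step 5**
Reactants: 5 (1S)-1,3,3-trimethylcyclohexane-1-carboxylic acid; 8 benzyl (2S)-3-bromo-2-methylpropanoate
Product: 11 benzyl (2R)-2-methyl-4-oxo-4-[(1S)-1,3,3-trimethylcyclohexyl]butanoate, via acid chloride 9 (not isolated), via alkylzinc bromide 10 (not isolated)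
Conditions: 5, (COCl)2, DMF (cat.), CH2Cl2, 0 °C → rt, then evaporation; 8, Zn dust, LiCl, THF, 40 °C; both combined, PdCl2(PPh3)2 (5 mol%), THF, 0 °C → rt
Reagents that add atoms: none
Why: Negishi acylation of a β-zincio ester (zinc homoenolate) with an acid chloride gives the γ-keto ester; zinc sits on CH2, so the chiral-pool α-methyl centre is carried over unchanged ((2S) in 8 becomes (2R) in 11 only through a change of priorities).

**Step 6**
Reactants: 11 benzyl (2R)-2-methyl-4-oxo-4-[(1S)-1,3,3-trimethylcyclohexyl]butanoate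
Product: 12 benzyl (2R,3Z)-2-methyl-4-[(trifluoromethanesulfonyl)oxy]-4-[(1S)-1,3,3-trimethylcyclohexyl]but-3-enoate
Conditions: KN(SiMe3)2 (1.05 equiv), THF, −78 °C; PhNTf2, −78 → 0 °C
Reagents that add atoms: N-phenylbis(trifluoromethanesulfonimide), O=S(=O)(N(c1ccccc1)S(=O)(=O)C(F)(F)F)C(F)(F)F
Why: Kinetic enolisation of the ketone (its only α-hydrogens are on the CH2, which is more acidic and less hindered than the ester α-H) followed by O-triflation gives the enol triflate; the tert-alkyl ketone should give the (Z)-enolate, though the alkene geometry has no consequence later.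

**Step 7**
Reactants: 12 benzyl (2R,3Z)-2-methyl-4-[(trifluoromethanesulfonyl)oxy]-4-[(1S)-1,3,3-trimethylcyclohexyl]but-3-enoate
Product: 13 benzyl (2R,3Z)-2-methyl-4-[(1S)-1,3,3-trimethylcyclohexyl]-5-(trimethylsilyl)pent-3-enoate
Conditions: Me3SiCH2MgCl, ZnCl2, THF, 0 °C; then 12, Pd(PPh3)4 (5 mol%), THF, 50 °C
Reagents that add atoms: (trimethylsilyl)methylmagnesium chloride, C[Si](C)(C)C[Mg]Cl
Why: Negishi cross-coupling of the enol triflate with a (trimethylsilyl)methylzinc reagent (oxidative addition, transmetalation, reductive elimination) gives the allylsilane with retention of alkene geometry, the weakly basic zinc reagent sparing the benzyl ester and its α-centre.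

**Step 8**
Reactants: 13 benzyl (2R,3Z)-2-methyl-4-[(1S)-1,3,3-trimethylcyclohexyl]-5-(trimethylsilyl)pent-3-enoate; 14 3-chloropropanoyl chloride
Product: 18 benzyl (2R)-2-{2-[(1S)-1,3,3-trimethylcyclohexyl]-6-[(trimethylsilyl)oxy]cyclohexa-1,5-dien-1-yl}propanoate, via chloro ketone 15 (not isolated), via vinyl ketone 16 (not isolated), via silyloxytriene 17 (not isolated)
Conditions: 14 (1.3 equiv), TiCl4 (2.2 equiv), CH2Cl2, −78 °C; i-Pr2NEt (8 equiv), −78 °C → rt; Me3SiOTf (2.5 equiv), 0 °C → rt; PhMe, 80 °C; non-aqueous work-up, used crude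
Reagents that add atoms: trimethylsilyl trifluoromethanesulfonate, C[Si](C)(C)OS(=O)(=O)C(F)(F)F
Why: TiCl4 activates 14 for SE2′ attack by the γ-carbon C2 of allylsilane 13 (silicon β-effect, loss of Me3SiCl), which forms C1–C2 and shifts the alkene to C3=C4; i-Pr2NEt then expels HCl to give vinyl ketone 16, Me3SiOTf/amine silylates its only enolisable position (C2–H) to the 3-silyloxy-hexatriene 17 (C5=C6–C1(OSiMe3)=C2–C3=C4), and heating closes C4–C5. The closest known reaction types are the Hosomi–Sakurai-type acylation of allylsilanes with acid chlorides and the thermal electrocyclisation of 3-oxy-substituted 1,3,5-hexatrienes to cyclohexadienyl ethers. The six-membered ring closes by a thermally allowed disrotatory 6π-electrocyclisation. No stereocentre is formed in 18 (the transient C2 centre of 15 and 16 is erased on enolisation), and the α-methyl ester centre and the quaternary carbon are untouched because neither a strong base nor a free carbocation at C3 intervenes. The step needs γ-regioselective acylation (secured by silicon), enolisation towards C2 only (16 has no other α-hydrogen) and the triene isomer with both vinyl groups cis on C1=C2 (the enol ether isomers should interconvert through the ammonium triflate buffer and only this one can cyclise). The enol ether double bond is thereby placed at C1=C6, the position that step 9 needs.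

**Step 9**
Reactants: 18 benzyl (2R)-2-{2-[(1S)-1,3,3-trimethylcyclohexyl]-6-[(trimethylsilyl)oxy]cyclohexa-1,5-dien-1-yl}propanoate
Product: 19 benzyl (2R)-2-[(5S)-5-(hydroxymethyl)-6-oxo-2-[(1S)-1,3,3-trimethylcyclohexyl]cyclohex-1-en-1-yl]propanoate
Conditions: aq. HCHO (5 equiv), Sc(OTf)3 (10 mol%), chiral 6,6′-bis(1-hydroxy-2,2-dimethylpropyl)-2,2′-bipyridine (12 mol%, the enantiomer that gives the (5S)-aldol), DME/H2O 9:1, −20 °C
Reagents that add atoms: formaldehyde, C=O
Why: Catalytic asymmetric aqueous Mukaiyama aldol (hydroxymethylation) of a silicon enolate, which reacts at the enol ether carbon C6 (C3 is blocked and not activated), the chiral scandium–bipyridine complex choosing the face of C6 so that the new stereocentre is set as (S) by the catalyst and not by the remote centres.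

**Step 10**
Reactants: 19 benzyl (2R)-2-[(5S)-5-(hydroxymethyl)-6-oxo-2-[(1S)-1,3,3-trimethylcyclohexyl]cyclohex-1-en-1-yl]propanoate
Product: 20 benzyl (2R)-2-[(5S)-5-[(formyloxy)methyl]-6-oxo-2-[(1S)-1,3,3-trimethylcyclohexyl]cyclohex-1-en-1-yl]propanoate
Conditions: HCO2Ac (3 equiv), pyridine, CH2Cl2, −20 → 0 °C
Reagents that add atoms: acetic formic anhydride, CC(=O)OC=O
Why: O-Formylation of the primary alcohol by acyl transfer from the more electrophilic formyl carbon of the mixed anhydride, run cold with a weak base so that β-elimination and epimerisation at the ketone α-carbon C6 are avoided.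

**Step 11**
Reactants: 20 benzyl (2R)-2-[(5S)-5-[(formyloxy)methyl]-6-oxo-2-[(1S)-1,3,3-trimethylcyclohexyl]cyclohex-1-en-1-yl]propanoate
Product: 21 (2R)-2-[(5S)-5-[(formyloxy)methyl]-6-oxo-2-[(1S)-1,3,3-trimethylcyclohexyl]cyclohex-1-en-1-yl]propanoic acid
Conditions: H2 (1 atm), Pd/C (10%), EtOAc, rt
Reagents that add atoms: none
Why: Hydrogenolysis of the benzyl ester under neutral conditions releases the acid, and the formate, the base-sensitive β-acyloxy ketone and the hindered tetrasubstituted enone should survive.

**Compound list**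

1 | 3-methylcyclohex-2-en-1-one | CC1=CC(=O)CCC1 | starting material
2 | phenylboronic acid | OB(O)c1ccccc1 | starting material
3 | (3S)-3-methyl-3-phenylcyclohexan-1-one | c1ccccc1[C@@]2(C)CCCC(=O)C2 | intermediate
4 | [(1S)-1,3,3-trimethylcyclohexyl]benzene | c1ccccc1[C@@]2(C)CCCC(C)(C)C2 | intermediate
5 | (1S)-1,3,3-trimethylcyclohexane-1-carboxylic acid | OC(=O)[C@@]1(C)CCCC(C)(C)C1 | intermediate
6 | methyl (2S)-3-bromo-2-methylpropanoate | C[C@@H](C(=O)OC)CBr | starting material
7 | benzyl alcohol | OCc1ccccc1 | starting material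
8 | benzyl (2S)-3-bromo-2-methylpropanoate | C[C@@H](C(=O)OCc1ccccc1)CBr | intermediate
9 | (1S)-1,3,3-trimethylcyclohexane-1-carbonyl chloride | ClC(=O)[C@@]1(C)CCCC(C)(C)C1 | intermediate
10 | bromo[(2S)-3-(benzyloxy)-2-methyl-3-oxopropyl]zinc | C[C@@H](C(=O)OCc1ccccc1)C[Zn]Br | intermediate
11 | benzyl (2R)-2-methyl-4-oxo-4-[(1S)-1,3,3-trimethylcyclohexyl]butanoate | C[C@@H](C(=O)OCc1ccccc1)CC(=O)[C@@]2(C)CCCC(C)(C)C2 | intermediate
12 | benzyl (2R,3Z)-2-methyl-4-[(trifluoromethanesulfonyl)oxy]-4-[(1S)-1,3,3-trimethylcyclohexyl]but-3-enoate | C[C@@H](C(=O)OCc1ccccc1)/C=C(\OS(=O)(=O)C(F)(F)F)[C@@]2(C)CCCC(C)(C)C2 | intermediate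
13 | benzyl (2R,3Z)-2-methyl-4-[(1S)-1,3,3-trimethylcyclohexyl]-5-(trimethylsilyl)pent-3-enoate | C[C@@H](C(=O)OCc1ccccc1)/C=C(\C[Si](C)(C)C)[C@@]2(C)CCCC(C)(C)C2 | intermediate
14 | 3-chloropropanoyl chloride | ClCCC(=O)Cl | starting material
15 | benzyl (2R)-6-chloro-2-methyl-4-oxo-3-{1-[(1S)-1,3,3-trimethylcyclohexyl]ethenyl}hexanoate (both C3 epimers) | C[C@@H](C(=O)OCc1ccccc1)C(C(=O)CCCl)C(=C)[C@@]2(C)CCCC(C)(C)C2 | intermediate
16 | benzyl (2R)-2-methyl-4-oxo-3-{1-[(1S)-1,3,3-trimethylcyclohexyl]ethenyl}hex-5-enoate (both C3 epimers) | C[C@@H](C(=O)OCc1ccccc1)C(C(=O)C=C)C(=C)[C@@]2(C)CCCC(C)(C)C2 | intermediate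
17 | benzyl (2R,3E)-2-methyl-3-{1-[(1S)-1,3,3-trimethylcyclohexyl]ethenyl}-4-[(trimethylsilyl)oxy]hexa-3,5-dienoate (the isomer that cyclises) | C[C@@H](C(=O)OCc1ccccc1)/C(C(=C)[C@@]2(C)CCCC(C)(C)C2)=C(\O[Si](C)(C)C)C=C | intermediate
18 | benzyl (2R)-2-{2-[(1S)-1,3,3-trimethylcyclohexyl]-6-[(trimethylsilyl)oxy]cyclohexa-1,5-dien-1-yl}propanoate | C[C@@H](C(=O)OCc1ccccc1)C1=C([C@@]2(C)CCCC(C)(C)C2)CCC=C1O[Si](C)(C)C | intermediate
19 | benzyl (2R)-2-[(5S)-5-(hydroxymethyl)-6-oxo-2-[(1S)-1,3,3-trimethylcyclohexyl]cyclohex-1-en-1-yl]propanoate | C[C@@H](C(=O)OCc1ccccc1)C1=C([C@@]2(C)CCCC(C)(C)C2)CC[C@@H](CO)C1=O | intermediate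
20 | benzyl (2R)-2-[(5S)-5-[(formyloxy)methyl]-6-oxo-2-[(1S)-1,3,3-trimethylcyclohexyl]cyclohex-1-en-1-yl]propanoate | C[C@@H](C(=O)OCc1ccccc1)C1=C([C@@]2(C)CCCC(C)(C)C2)CC[C@@H](COC=O)C1=O | intermediate
21 | (2R)-2-[(5S)-5-[(formyloxy)methyl]-6-oxo-2-[(1S)-1,3,3-trimethylcyclohexyl]cyclohex-1-en-1-yl]propanoic acid | C[C@@H](C(=O)O)C1=C([C@@]2(C)CCCC(C)(C)C2)CC[C@@H](COC=O)C1=O | target

**Step count.** Total: 11 steps. Longest linear sequence: 10 steps (steps 1–3 and 5–11); step 4 is a one-step side branch.

**Steps most likely to fail**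

1. Step 8. The one-pot sequence may divert before the ring closes. The vinyl ketone can oligomerise by intermolecular Michael or Diels–Alder reaction with the electron-rich dienol ether. Residual titanium Lewis acid can trigger a cationic closure with a skeletal shift next to the quaternary carbon or lactonisation onto the ester. The triene isomer that cannot cyclise may also accumulate. The fallback is a different [3+3] annulation that joins the same two ring bonds by two sequential ene reactions. It sets out from 11: Takai–Lombardo methylenation (Zn, CH2Br2, TiCl4, THF) gives the 1,1-disubstituted alkene F1. Acrolein and Me2AlCl in CH2Cl2 then effect an intermolecular conjugate ene reaction (C4–C5) followed by an intramolecular carbonyl-ene closure (C1–C2) to the cyclohexenol F2. Oxidation with DMP gives the β,γ-unsaturated ketone F3, and DBU moves the double bond into conjugation to give the enone F4. Kinetic deprotonation at C6 with LiN(i-Pr)2 in the presence of Me3SiCl at −78 °C comes back to the route at 18.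

2. Step 9. Facial discrimination by the chiral scandium complex may be poor on a hindered cyclic 2-silyloxy diene, and protodesilylation in the aqueous medium may compete with the aldol. The fallback replaces the Lewis-acid Mukaiyama aldol by a reagent-controlled boron aldol. It sets out from 18: aqueous citric acid in THF gives the enone F5 (the same enone as F4). Ipc2BCl (the enantiomer that delivers the (5S)-aldol) and Et3N in Et2O form the boron dienolate on the C6 side, and gaseous formaldehyde from cracked paraformaldehyde is added at −78 °C. Release of the borinate with diethanolamine comes back to the route at 19.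

3. Step 2. The intermediate tertiary cation may lose a proton to give a methylcyclohexene instead of accepting the second methyl group. The fallback builds the gem-dimethyl group from a cyclopropane. It sets out from 3: Wittig methylenation (Ph3P=CH2, THF) gives the exocyclic alkene F6, and Simmons–Smith cyclopropanation (Et2Zn, CH2I2, CH2Cl2) gives the spirocyclopropane F7. Hydrogenolysis (H2 1 atm, PtO2, AcOH) cleaves the least substituted cyclopropane bond and comes back to the route at 4.

**Further compounds**

F1 | step 8 | benzyl (2R)-2-methyl-4-[(1S)-1,3,3-trimethylcyclohexyl]pent-4-enoate | C[C@@H](C(=O)OCc1ccccc1)CC(=C)[C@@]2(C)CCCC(C)(C)C2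
F2 | step 8 | benzyl (2R)-2-{2-hydroxy-6-[(1S)-1,3,3-trimethylcyclohexyl]cyclohex-5-en-1-yl}propanoate (epimers at the two new ring carbons) | C[C@@H](C(=O)OCc1ccccc1)C1C(O)CCC=C1[C@@]2(C)CCCC(C)(C)C2
F3 | step 8 | benzyl (2R)-2-{2-oxo-6-[(1S)-1,3,3-trimethylcyclohexyl]cyclohex-5-en-1-yl}propanoate (epimers at the ring carbon between C=O and C=C) | C[C@@H](C(=O)OCc1ccccc1)C1C(=O)CCC=C1[C@@]2(C)CCCC(C)(C)C2
F4 | step 8 | benzyl (2R)-2-{6-oxo-2-[(1S)-1,3,3-trimethylcyclohexyl]cyclohex-1-en-1-yl}propanoate | C[C@@H](C(=O)OCc1ccccc1)C1=C([C@@]2(C)CCCC(C)(C)C2)CCCC1=O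
F5 | step 9 | benzyl (2R)-2-{6-oxo-2-[(1S)-1,3,3-trimethylcyclohexyl]cyclohex-1-en-1-yl}propanoate (same compound as F4) | C[C@@H](C(=O)OCc1ccccc1)C1=C([C@@]2(C)CCCC(C)(C)C2)CCCC1=O
F6 | step 2 | [(1S)-1-methyl-3-methylidenecyclohexyl]benzene | c1ccccc1[C@@]2(C)CCCC(=C)C2
F7 | step 2 | (5S)-5-methyl-5-phenylspiro[2.5]octane | c1ccccc1[C@@]2(C)CCCC3(CC3)C2
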